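**Strategy**

The central quinone ring is the enol form of a 3,6-diaryl-cyclohexane-1,2,4,5-tetraone. Each aryl-bearing ring carbon lies between two oxygenated ring carbons, so it is the acidic carbon of a 1,3-dicarbonyl unit, and the ring divides into a 1,4-diaryl-butane-2,3-dione and an oxalyl unit. As in atromentin biosynthesis, the key step joins benzylic carbons to oxoacyl carbons: the dienolate of the diketone is C-acylated by di-tert-butyl oxalate, and the second benzylic enolate closes the six-membered ring onto the remaining oxoester (Claisen, then Dieckmann). The precursor is 1,4-bis(4-silyloxyphenyl)butane-2,3-dione. The silyl-protected quinonediol is then esterified twice with the (2Z,4S,5S)-epoxyhexenoyl unit and desilylated.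

Key step: step 3

Remark: compounds 1, 2, 6, 9 and 12 are taken as catalogue compounds. Diepoxide 2 is used as its commercial stereoisomer mixture, because both carbinol centres of 4 become carbonyl carbons in step 2. Compound 8 is drawn as one of its equivalent enol tautomers.

**Route**

Step 1
Reactants: 1 (4-bromophenoxy)(tert-butyl)dimethylsilane; 2 1,3-butadiene diepoxide
Product: 4 1,4-bis[4-(tert-butyldimethylsilyloxy)phenyl]butane-2,3-diol (diastereomer mixture), via aryl Grignard reagent 3 (not isolated)
Conditions: 1 (2.4 equiv), Mg, THF, reflux; then CuI (10 mol %), 2 (1.0 equiv), THF, −30 °C → 0 °C; aq. NH4Cl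
Reagents that add atoms: none
Why: Copper-catalysed Grignard opening of both terminal epoxides at their CH2 carbons (SN2) should give the 1,4-diaryl-2,3-diol, whose carbinol configurations do not matter because both centres are oxidised in step 2.

Step 2
Reactants: 4 1,4-bis[4-(tert-butyldimethylsilyloxy)phenyl]butane-2,3-diol
Product: 5 1,4-bis[4-(tert-butyldimethylsilyloxy)phenyl]butane-2,3-dione
Conditions: (COCl)2, DMSO, CH2Cl2, −78 °C; Et3N, −78 °C → 0 °C
Reagents that add atoms: none
Why: Swern oxidation should convert both secondary alcohols into ketones without cleaving the central C–C bond of the 1,2-diol and without touching the aryl silyl ethers.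

Step 3
Reactants: 5 1,4-bis[4-(tert-butyldimethylsilyloxy)phenyl]butane-2,3-dione; 6 di-tert-butyl oxalate
Product: 8 2,5-bis[4-(tert-butyldimethylsilyloxy)phenyl]-3,6-dihydroxy-1,4-benzoquinone, via open-chain trioxo ester 7 (not isolated)
Conditions: 5 added to LiN(SiMe3)2 (4.2 equiv), THF, −78 °C; 6 (1.05 equiv) added slowly, −78 °C → 40 °C; cold dil. aq. HCl
Reagents that add atoms: none
Why: LiN(SiMe3)2 removes both benzylic protons of the 1,2-diketone, the dienediolate undergoes a crossed Claisen C-acylation by the non-enolisable oxalate to give 7, and the remaining benzylic enolate of 7 attacks the tert-butyl oxoester carbonyl in a Dieckmann condensation; loss of tert-butoxide and two further deprotonations give the dianion of the 3,6-diaryl-2,5-dihydroxyquinone, a doubly vinylogous carboxylate that is the thermodynamic sink. The closest known reaction type is the double Claisen annulation of dibenzyl-type ketones or diesters with dialkyl oxalates to cyclic polyketones, and the bond pattern is that of the biosynthetic condensation of two 4-hydroxyphenylpyruvate units. The six-membered carbocycle is closed in a 6-(enolexo)-exo-trig mode, the new bond joining an aryl-bearing ring carbon to an oxygen-bearing, oxalate-derived ring carbon. No stereocentre is formed. The step needs C- over O-acylation and 1:1 annulation over acylation of one diketone by two oxalates: lithium enolates and oxalate esters favour C-acylation, slow addition keeps the oxalate from being in excess, and the second acylation is intramolecular. Only hindered LiOtBu is set free, which should leave the aryl silyl ethers in place.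

Step 4
Reactants: 9 (E)-but-2-en-1-ol
Product: 10 [(2S,3S)-3-methyloxiran-2-yl]methanol
Conditions: Ti(OiPr)4 (5 mol %), L-(+)-diisopropyl tartrate (6 mol %), t-BuOOH, 4 Å molecular sieves, CH2Cl2, −20 °C
Reagents that add atoms: tert-butyl hydroperoxide, CC(C)(C)OO
Why: Sharpless asymmetric epoxidation with the L-(+)-tartrate ligand should deliver oxygen to the face of the (E)-allylic alcohol that gives the (2S,3S)-epoxide, the trans relationship following from stereospecific syn addition to the E-alkene.

Step 5
Reactants: 10 [(2S,3S)-3-methyloxiran-2-yl]methanol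
Product: 11 (2R,3S)-3-methyloxirane-2-carbaldehyde
Conditions: (COCl)2, DMSO, CH2Cl2, −78 °C; Et3N; pentane, filtration, cold concentration, used crude
Reagents that add atoms: none
Why: Swern oxidation with non-aqueous work-up should give the volatile epoxy aldehyde without epimerisation, since the α-carbon is held in the oxirane ring (the descriptor changes from S to R only through the priority rules).

Step 6
Reactants: 11 (2R,3S)-3-methyloxirane-2-carbaldehyde; 12 methyl 2-[bis(2,2,2-trifluoroethoxy)phosphoryl]acetate
Product: 13 methyl (2Z,4S,5S)-4,5-epoxyhex-2-enoate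
Conditions: 12, KN(SiMe3)2, 18-crown-6, THF, −78 °C; then 11
Reagents that add atoms: none
Why: Still–Gennari olefination should give the (Z)-enoate under kinetic control, because the electron-poor phosphonate makes oxaphosphetane collapse faster than equilibration, and the two epoxide centres are not involved.

Step 7
Reactants: 13 methyl (2Z,4S,5S)-4,5-epoxyhex-2-enoate
Product: 14 potassium (2Z,4S,5S)-4,5-epoxyhex-2-enoate
Conditions: KOSiMe3 (1.05 equiv), Et2O, 0 °C → rt; salt collected by filtration
Reagents that add atoms: potassium trimethylsilanolate, C[Si](C)(C)[O-].[K+]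
Why: Anhydrous silanolate-mediated ester cleavage should give the carboxylate salt directly, so the free (Z)-epoxy acid, which could lactonise onto the epoxide to a butenolide, is never formed, and neither the Z-alkene nor the stereocentres are touched.

Step 8
Reactants: 8 2,5-bis[4-(tert-butyldimethylsilyloxy)phenyl]-3,6-dihydroxy-1,4-benzoquinone; 14 potassium (2Z,4S,5S)-4,5-epoxyhex-2-enoate
Product: 16 2,5-bis[4-(tert-butyldimethylsilyloxy)phenyl]-3,6-dioxocyclohexa-1,4-diene-1,4-diyl bis[(2Z,4S,5S)-4,5-epoxyhex-2-enoate], via epoxyhexenoyl chloride 15 (not isolated)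
Conditions: 14 (2.6 equiv), (COCl)2 (2.4 equiv), DMF (cat.), CH2Cl2, −20 °C → 0 °C; then 8, 2,6-lutidine (2.5 equiv), CH2Cl2, −40 °C → 0 °C
Reagents that add atoms: none
Why: O-acylation of the two strongly acidic enolic hydroxyls (vinylogous carboxylic acids) by an acid chloride made HCl-free from the carboxylate salt is a mixed-anhydride-type esterification, in which the hindered base should avoid Z-to-E isomerisation, the sub-stoichiometric oxalyl chloride cannot chlorinate the quinone, and the phenols are masked.

Step 9
Reactants: 16 2,5-bis[4-(tert-butyldimethylsilyloxy)phenyl]-3,6-dioxocyclohexa-1,4-diene-1,4-diyl bis[(2Z,4S,5S)-4,5-epoxyhex-2-enoate]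
Product: 17 2,5-bis(4-hydroxyphenyl)-3,6-dioxocyclohexa-1,4-diene-1,4-diyl bis[(2Z,4S,5S)-4,5-epoxyhex-2-enoate] (CNP0407724.1)
Conditions: Et3N·3HF, THF/MeCN, 0 °C → rt
Reagents that add atoms: none
Why: Fluoride cleavage of the aryl silyl ethers with near-neutral, non-basic Et3N·3HF should free both phenols without opening the epoxides, cleaving or transferring the enol esters, or isomerising the (Z)-enoates.

**Compound list**

1 | (4-bromophenoxy)(tert-butyl)dimethylsilane | CC(C)(C)[Si](C)(C)Oc1ccc(Br)cc1 | starting material
2 | 1,3-butadiene diepoxide (2,2'-bioxirane, stereoisomer mixture) | C1OC1C1CO1 | starting material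
3 | [4-(tert-butyldimethylsilyloxy)phenyl]magnesium bromide | CC(C)(C)[Si](C)(C)Oc1ccc([Mg]Br)cc1 | intermediate
4 | 1,4-bis[4-(tert-butyldimethylsilyloxy)phenyl]butane-2,3-diol (diastereomer mixture) | CC(C)(C)[Si](C)(C)Oc1ccc(CC(O)C(O)Cc2ccc(O[Si](C)(C)C(C)(C)C)cc2)cc1 | intermediate
5 | 1,4-bis[4-(tert-butyldimethylsilyloxy)phenyl]butane-2,3-dione | CC(C)(C)[Si](C)(C)Oc1ccc(CC(=O)C(=O)Cc2ccc(O[Si](C)(C)C(C)(C)C)cc2)cc1 | intermediate
6 | di-tert-butyl oxalate | CC(C)(C)OC(=O)C(=O)OC(C)(C)C | starting material
7 | tert-butyl 3,6-bis[4-(tert-butyldimethylsilyloxy)phenyl]-2,4,5-trioxohexanoate | CC(C)(C)OC(=O)C(=O)C(c1ccc(O[Si](C)(C)C(C)(C)C)cc1)C(=O)C(=O)Cc1ccc(O[Si](C)(C)C(C)(C)C)cc1 | intermediate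
8 | 2,5-bis[4-(tert-butyldimethylsilyloxy)phenyl]-3,6-dihydroxy-1,4-benzoquinone | CC(C)(C)[Si](C)(C)Oc1ccc(cc1)C1=C(O)C(=O)C(=C(O)C1=O)c1ccc(O[Si](C)(C)C(C)(C)C)cc1 | intermediate
9 | (E)-but-2-en-1-ol | C/C=C/CO | starting material
10 | [(2S,3S)-3-methyloxiran-2-yl]methanol | C[C@@H]1O[C@H]1CO | intermediate
11 | (2R,3S)-3-methyloxirane-2-carbaldehyde | C[C@@H]1O[C@H]1C=O | intermediate
12 | methyl 2-[bis(2,2,2-trifluoroethoxy)phosphoryl]acetate | COC(=O)CP(=O)(OCC(F)(F)F)OCC(F)(F)F | starting material
13 | methyl (2Z,4S,5S)-4,5-epoxyhex-2-enoate | C[C@@H]1O[C@H]1/C=C\C(=O)OC | intermediate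
14 | potassium (2Z,4S,5S)-4,5-epoxyhex-2-enoate | C[C@@H]1O[C@H]1/C=C\C(=O)[O-].[K+] | intermediate
15 | (2Z,4S,5S)-4,5-epoxyhex-2-enoyl chloride | C[C@@H]1O[C@H]1/C=C\C(Cl)=O | intermediate
16 | 2,5-bis[4-(tert-butyldimethylsilyloxy)phenyl]-3,6-dioxocyclohexa-1,4-diene-1,4-diyl bis[(2Z,4S,5S)-4,5-epoxyhex-2-enoate] | C[C@@H]1O[C@H]1/C=C\C(=O)OC1=C(c2ccc(O[Si](C)(C)C(C)(C)C)cc2)C(=O)C(OC(=O)/C=C\[C@@H]2O[C@H]2C)=C(c2ccc(O[Si](C)(C)C(C)(C)C)cc2)C1=O | intermediate
17 | 2,5-bis(4-hydroxyphenyl)-3,6-dioxocyclohexa-1,4-diene-1,4-diyl bis[(2Z,4S,5S)-4,5-epoxyhex-2-enoate] | C[C@@H]1O[C@H]1/C=C\C(=O)OC1=C(c2ccc(O)cc2)C(=O)C(OC(=O)/C=C\[C@@H]2O[C@H]2C)=C(c2ccc(O)cc2)C1=O | target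

**Step count**

Total step count: 9.
Longest linear sequence: 6 steps (steps 4, 5, 6, 7, 8, 9); the quinone branch (steps 1, 2, 3) joins at step 8.

**Steps most likely to fail**

Step 3. What may go wrong: acylation at enolate oxygen, acylation of one diketone by two oxalate molecules before the ring closes, slow closure onto the hindered tert-butyl oxoester, or loss of the aryl silyl ethers to the alkoxide set free. Fallback, from 5: Me3SiOTf/Et3N should convert the diketone into the bis(silyl) dienol ether (1Z,3Z)-1,4-bis[4-(tert-butyldimethylsilyloxy)phenyl]-2,3-bis(trimethylsilyloxy)buta-1,3-diene F1. F1 is then cyclised with oxalyl chloride and catalytic Me3SiOTf in CH2Cl2 at −78 °C → rt. This is a double Mukaiyama-type C-acylation under neutral, alkoxide-free conditions that closes the same ring between an aryl-bearing carbon and an oxalyl carbon. Aqueous work-up returns to the route at 8.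

Step 8. What may go wrong: Z-to-E isomerisation or chloride opening of the epoxide while the acid is activated, and sluggish acylation of the weakly nucleophilic quinonate. Fallback, from 8: the polarity of the esterification is reversed. Oxalyl chloride with catalytic DMF should turn the two enolic hydroxyls into vinylogous acid chlorides, giving 2,5-dichloro-3,6-bis[4-(tert-butyldimethylsilyloxy)phenyl]-1,4-benzoquinone F2. Addition–elimination of carboxylate 14 at both C–Cl positions (18-crown-6, MeCN, 0 °C) then returns to the route at 16, so the epoxy acid acts only as a nucleophile and is never activated.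

Step 9. What may go wrong: acyl transfer from the enol esters to the liberated phenols, hydrolysis of the enol esters, or epoxide opening during fluoride treatment. Fallback, from 8: the protecting groups are removed before the sensitive esters are present. Bu4NF in THF with acidic work-up should give 2,5-dihydroxy-3,6-bis(4-hydroxyphenyl)-1,4-benzoquinone (atromentin) F3. Its two enolic hydroxyls are far more acidic than the phenols and are the only ones ionised by 2,6-lutidine (2.0 equiv). They are acylated selectively with acid chloride 15 (2.0 equiv, CH2Cl2, −78 °C), which reaches 17 directly with no final deprotection.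

**Further compounds**

F1 | step 3 | (1Z,3Z)-1,4-bis[4-(tert-butyldimethylsilyloxy)phenyl]-2,3-bis(trimethylsilyloxy)buta-1,3-diene | CC(C)(C)[Si](C)(C)Oc1ccc(cc1)/C=C(\O[Si](C)(C)C)/C(O[Si](C)(C)C)=C/c1ccc(O[Si](C)(C)C(C)(C)C)cc1
F2 | step 8 | 2,5-dichloro-3,6-bis[4-(tert-butyldimethylsilyloxy)phenyl]-1,4-benzoquinone | CC(C)(C)[Si](C)(C)Oc1ccc(cc1)C1=C(Cl)C(=O)C(=C(Cl)C1=O)c1ccc(O[Si](C)(C)C(C)(C)C)cc1
F3 | step 9 | 2,5-dihydroxy-3,6-bis(4-hydroxyphenyl)-1,4-benzoquinone (atromentin) | Oc1ccc(cc1)C1=C(O)C(=O)C(=C(O)C1=O)c1ccc(O)cc1
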